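Late in the noon run the target has stopped, 24.3% at 2.00 min and 24.5% at 4.00 min, while the substrate still falls from 53.8% to 33.2%. The first substrate readings of the three runs are nearly equal (89.5%, 89.5%, 89.1%), so I take the supply of substrate towards target to be independent of reagent.

| setting | noon | midnight | summer | north | north-west | east | north-east |
|---|---|---|---|---|---|---|---|
| substrate | 0.25 M | 0.25 M | 0.35 M | 1.0 M | 0.50 M | 0.25 M | 0.15 M |
| reagent | 0.36 equiv | 0.71 equiv | 1.3 equiv | 0.430 equiv | 0.430 equiv | 1.30 equiv | 1.30 equiv |
| remark | run made earlier | run made earlier | run made earlier |  |  |  |  |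
| time |  |  |  | 4.0 min | 4.0 min | 4.0 min | 4.0 min |

| run | time / min | target / % | substrate / % |
|---|---|---|---|
| noon | 0.333 | 4.7 | 89.5 |
| noon | 0.667 | 10.5 | 80.7 |
| noon | 1.00 | 16.2 | 72.2 |
| noon | 2.00 | 24.3 | 53.8 |
| noon | 4.00 | 24.5 | 33.2 |
| midnight | 0.333 | 6.5 | 89.5 |
| midnight | 0.667 | 13.0 | 80.6 |
| midnight | 1.00 | 19.6 | 72.0 |
| midnight | 2.00 | 31.4 | 53.1 |
| midnight | 4.00 | 35.4 | 31.5 |
| summer | 0.333 | 7.6 | 89.1 |
| summer | 1.00 | 21.7 | 71.6 |
| summer | 2.00 | 33.5 | 52.6 |
| summer | 3.00 | 36.7 | 39.2 |
| summer | 4.00 | 37.3 | 30.5 |

(readings scatter by 0.3 percentage points)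

* ranking by amount of target, in percent of the substrate charged, from high to low, at 4.0 min (north / north-west / east / north-east)
* the amount of target, in percent of the substrate charged of the flask you put first, at 4.0 min
* the amount of target, in percent of the substrate charged of the flask you put last, at 4.0 min



I write the balance of the reagent: the charge C = c(reagent) at the start divides into target and a loss. My assumption is that this loss goes with the square of c(reagent), against a supply going with c(substrate). In this rough reckoning of mine, target then has two limits, C and a ceiling M that grows with the root of c(substrate), joined like two resistances: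

c(target) = C·M/(C + M)

Solved for M, the last readings give 0.192 M for noon at 0.25 M and 0.183 M for summer at 0.35 M. Scaled by the root, noon gives my upper bound and summer my lower:

north-east: 49.5% to 56.2%

east: 41.9% to 48.2%

north-west: 21.7% to 24.0%

north: 18.0% to 20.3%

The forecast says east > north-east > north-west > north, with 36.5% and 29.5%, and holds that east and north-east “should resemble the midnight and summer runs”. Its top, said of east, stands below my lower bound for east, and its low, said of north, above my upper bound for north.

The flasks give north-east > east > north-west > north, with 48.8% and 19.3%.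

    substrate ⇌ tautomer (K = 3.00, k = 0.330 min⁻¹)
    substrate + reagent → isomer of the product (k = 0.0420 L mol⁻¹ min⁻¹)
    reagent + tautomer → target (k = 48.0 L mol⁻¹ min⁻¹)
    2 reagent → homo dimer (k = 4.00 L mol⁻¹ min⁻¹)

North-east lies 0.70 percentage points under my lower bound, and north lies inside its bracket. In north at 4.00 min, reagent, the limiting reagent there, stands at 0%. Of the 0.430 M charged to north, the homo dimer holds 0.232 M, the target 0.193 M and the isomer of the product 0.00515 M. The ceiling M, scaled to north's equivalents at 2.5 M of substrate, gives 13.5% to 15.5% of target, and that flask holds 13.9%.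

(Readings and results are simulated for an exercise; the scatter is artificial.)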